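Abbreviations: TIPS = triisopropylsilyl, Piv = pivaloyl (2,2-dimethylpropanoyl), prenyl = 3-methylbut-2-enyl. Flavone numbering (O1, C2 to C8a, C1' to C6') is used for the ring system.

## Analysis of the target

The target is a flavone: a 4H-chromen-4-one (rings A and C) with a para-substituted phenyl ring B on C2. It has no stereocentre, so the problem is one of regiochemistry and of telling five oxygen functions apart. Ring A is a 1,2,3,5-tetraoxygenated benzene in which only C6 carries hydrogen. O1 and the free 7-hydroxyl flank the 8-methoxy group, and the chelated 5-hydroxyl lies para to it, so closing ring C through the wrong phenolic oxygen would give the 6-methoxy isomer. The two prenyl ethers, on C3 of ring C and on C4' of ring B, are the sensitive groups. They are lost in acid, reduced under hydrogenolysis and attacked by peracids and dioxiranes. Benzyl or acetal groups therefore cannot be removed late, and no electrophilic oxidant can be used once the prenyl ethers are present. The protecting groups on O5 and O7 must leave under conditions that spare allylic ethers. The hard part is building the fully substituted ring A with its oxygens differentiated and fusing ring C to it in the right orientation. The strategy rests on the position of C4: this carbonyl carbon is bonded to C4a of ring A on one side and to the C3–C2 unit carrying ring B on the other, and C2 is bonded to O1. Ring C can therefore be read as an ortho-iodophenol (C4a–I, C8a–OH), one molecule of carbon monoxide (C4) and an arylacetylene (C3, C2 and ring B).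

## Retrosynthetic reasoning

**21 to 20.** The O5–Si and O7–Si bonds are cut last. Silyl ethers are the only common phenol protection that leaves with fluoride, a reagent indifferent to prenyl ethers. TIPS is preferred to smaller silyl groups because these two ethers must first survive a hot secondary amine, a lithium amide, buffered peroxide and carbonate.

**20 to 19 and 10.** The O3–CH2 bond is cut. In flavonol 19 the enolic 3-hydroxyl is the only free hydroxyl, so its alkylation with prenyl bromide 10 needs no selectivity.

**19 to 16.** The C3–O bond is cut. The alkyne used to build ring C delivers C3 as a CH, so the oxygen must be added afterwards. Epoxidation of C2=C3 is excluded by the prenyl alkene. The C3–H of a 2-arylchromone can instead be removed by a hindered lithium amide to give 17, which is borylated to 18 and oxidised with peroxide at boron. This sequence touches neither the alkene nor the silyl ethers.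

**16 to 8, 12 and 13.** This is the central disconnection: C4a–C4, C4–C3 and O1–C2 are cut together, which removes ring C completely. What remains is iodophenol 8, carbon monoxide 13 and arylacetylene 12. The cut is made here because it is the only one that separates the molecule into a ring A piece and a ring B piece of similar size while using a one-carbon unit for C4. It also allows the 4'-prenyl ether to be in place from the start. In the forward direction, palladium has to insert into a C–I bond with two ortho substituents, take up 13 before the alkyne, and release ynone 14. A secondary amine must then steer the free phenol to the six-membered ring by way of enaminone 15. The orientation of ring C is fixed beforehand: in 8 the only free hydroxyl ortho to iodine is the one next to the methoxy group.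

**8 to 7.** The O7–Si bond is cut. In iodo-diol 7 the two hydroxyls differ in their surroundings: one has the methoxy group as its only ortho neighbour, the other lies between methoxy and iodine. A bulky silyl chloride should take the less hindered one and leave the future O1 free.

**7 to 6.** The C–I bond is cut. Diol 6 is symmetric, so its two open ring positions are equivalent and mono-iodination can only give one product. The iodine lands between a hydroxyl and the silyloxy group, which is where C4a must be.

**6 to 5 to 4.** These are protecting-group operations that turn phenol 4 into 6: silyl onto the oxygen para to methoxy (the future O5), then pivalates off the two flanking oxygens. Pivalates are used earlier because they tolerate the borylation and offer no unhindered aromatic C–H of their own, as benzyl ethers would.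

**4 to 2 to 1.** The C–O bond para to the methoxy group is cut. In dipivalate 2 the carbon para to OMe carries the only C–H that is not ortho to a substituent, so a sterically governed C–H borylation (giving 3) and oxidation install this oxygen in one operation. This avoids a multi-step exchange of a carboxyl group for oxygen. Dipivalate 2 comes from commercial 2-methoxyresorcinol 1 by acylation.

**12 to 11 to 9 and 10.** The alkyne carbon–carbon triple bond is traced to an aldehyde by a one-carbon diazophosphonate homologation. Aldehyde 11 comes from 4-hydroxybenzaldehyde 9 and prenyl bromide 10 by O-alkylation.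

## Alternatives that were turned down

**Alternative 1: ring A by cycloaddition.**
- Disconnection: C8–C8a and C4a–C5 are cut, so ring A is made from two acyclic pieces.
- Forward key step: the electron-rich diene A1 (1,4-dimethoxy-1,3-bis(trimethylsilyloxy)buta-1,3-diene, used as a mixture of double-bond isomers) adds to bromoalkynoate A2 (methyl 3-bromopropiolate). Loss of the acetal alkoxy group and the silyl groups aromatises the adduct to benzoate A3 (methyl 2-bromo-4,6-dihydroxy-3-methoxybenzoate). The ester carbon is the future C4 and the bromine marks C8a.
- For: the positions of all six ring A substituents follow from the polarity of the two partners. No symmetric intermediate and no kinetic differentiation of two hydroxyls is needed. On this point it is stronger than the chosen route, which relies on a selective silylation (step 6).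
- Against: the diene terminus that must attack carries a methoxy group and is hindered. The carbon of A2 that it must attack carries bromide, so addition–elimination competes with annulation. A3 still has two free phenols to tell apart. Ring C is not yet made: a C4–C3 condensation with a ring B ketone, an O1–C8a aryl ether closure at a bromide flanked on both sides, and the C3 oxygenation all remain, each under base or copper at high temperature.
- Comparison: the complexity-building step is spent on ring A, which the chosen route reaches by six conventional steps from 1. The chosen route offers ring C with three bonds in a single convergent step (8 + 12 + 13 to 16) and a shorter path overall.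

**Alternative 2: ring C closed at C4–C4a.**
- Disconnection: the C4–C4a bond is cut, leading to aryloxyacrylic acid A4 ((E)-2-benzyloxy-3-(4-benzyloxyphenyl)-3-[5-benzyloxy-2-methoxy-3-(pivaloyloxy)phenoxy]prop-2-enoic acid).
- Forward key step: the carboxyl group is activated as a mixed anhydride with a perfluoroacyl anhydride. The acylium-type carbon attacks C4a, the only free position ortho to the ether oxygen, to give flavone A5 (3,5,4'-tris(benzyloxy)-8-methoxy-7-pivaloyloxyflavone).
- For: the C3 oxygen is carried in from the start, so no late lithiation and oxidation of the flavone is needed. Here it is stronger than the chosen route. It uses no transition metal, and the closure has no regiochemical choice.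
- Against: A4 is a tetrasubstituted enol ether whose carboxyl group must sit cis to the aryloxy group. Making it means adding a hindered phenol to a carbon that already bears an aryl group, with control of the double-bond geometry. The ring A phenol needed for A4 carries three different protecting groups, so it needs the same differentiation of the two oxygens beside OMe as compound 8, plus one more protecting-group operation. All benzyl groups of A5 must be hydrogenolysed before any prenyl group is present, so both prenyl ethers are introduced at the very end, relying on the low reactivity of the chelated 5-hydroxyl.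
- Comparison: it is longer before the key step and no simpler in ring A. The chosen route offers a trivial ring B partner (12, two steps) that already carries its prenyl ether.

**Alternative 3: ring A grown on a pyranone.**
- Disconnection: the C4a–C5 bond is cut, with C5 to C8 coming from a four-membered ring in cyclobutenone A6 (racemic 3-allyloxy-4-methoxy-4-[4-oxo-5-(prenyloxy)-6-(4-prenyloxyphenyl)-4H-pyran-2-yl]cyclobut-2-en-1-one).
- Forward key step: on heating to about 110 °C, A6 opens by 4π-electrocyclic cleavage to a dienylketene. This closes by 6π-electrocyclisation onto C3 of the pyranone and tautomerises to flavone A7 (7-allyloxy-5-hydroxy-8-methoxy-3,4'-diprenyloxyflavone).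
- For: each ring A oxygen comes from a different carbon of the cyclobutenone, so 5-OH, 7-O-allyl and 8-OMe are differentiated by construction. Both prenyl ethers and the C3 oxygen are already present, and only a deallylation remains. In regiocontrol and in the endgame it is stronger than the chosen route.
- Against: A6 requires a 2-metalated 3-alkoxy-6-aryl-4-pyranone, which is as hard to make as a flavone. It must add to the correct carbonyl of an unsymmetrical squaric acid derivative, and the tertiary alkoxide must then be methylated. The allyl enol ether of A6 can undergo sigmatropic rearrangement at the temperature of the ring expansion. The final deallylation must discriminate allyl from two prenyl ethers.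
- Comparison: the risk is spread over a long precursor synthesis. The chosen route offers short, conventional fragment syntheses and places the risk in one step of a known reaction type.

Key step: step 9

## Route

Remark on the chemistry: compounds 1, 9, 10 and 13 are taken as purchased. TIPS rather than a smaller silyl group is used on O5 and O7 because these ethers must outlast Et2NH at 90 °C, LiN(iPr)2 and K2CO3.

Step 1
Reactants: 1 2-methoxybenzene-1,3-diol (2-methoxyresorcinol)
Product: 2 2-methoxy-1,3-phenylene bis(2,2-dimethylpropanoate)
Conditions: PivCl, Et3N, DMAP (cat.), CH2Cl2, 0 °C to rt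
Reagents that add atoms: pivaloyl chloride, SMILES CC(C)(C)C(Cl)=O
Why: Acylation of both phenols with nucleophilic catalysis; pivalates withstand the iridium catalyst and the peroxide of step 2 and, unlike benzyl ethers, bring no unhindered aromatic C–H into the molecule.

Step 2
Reactants: 2 2-methoxy-1,3-phenylene bis(2,2-dimethylpropanoate)
Product: 4 5-hydroxy-2-methoxy-1,3-phenylene bis(2,2-dimethylpropanoate), via pinacol arylboronate 3 (not isolated)
Conditions: [Ir(OMe)(cod)]2 (1.5 mol %), 4,4'-di-tert-butyl-2,2'-bipyridine (3 mol %), B2pin2, THF, 80 °C; then KHSO5 (as 2KHSO5·KHSO4·K2SO4), acetone–H2O, 0 °C to rt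
Reagents that add atoms: potassium peroxymonosulfate, SMILES [K+].[O-]S(=O)(=O)OO (the phenol oxygen); bis(pinacolato)diboron, SMILES CC1(C)OB(OC1(C)C)B1OC(C)(C)C(C)(C)O1 (boron and pinacol of intermediate 3 only)
Why: Sterically governed iridium-catalysed C–H borylation can reach only C5, the one C–H of 2 that is not ortho to a substituent; oxidation of the C–B bond (aryl shift from boron to oxygen) then gives the phenol para to the methoxy group in the same flask.

Step 3
Reactants: 4 5-hydroxy-2-methoxy-1,3-phenylene bis(2,2-dimethylpropanoate)
Product: 5 2-methoxy-5-(triisopropylsilyloxy)-1,3-phenylene bis(2,2-dimethylpropanoate)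
Conditions: TIPSCl, imidazole, DMF, rt
Reagents that add atoms: chlorotriisopropylsilane, SMILES CC(C)[Si](Cl)(C(C)C)C(C)C
Why: Imidazole-promoted silylation of an unhindered phenol; it places the fluoride-labile group on the future O5, and the meta relationship to the esters rules out acyl migration.

Step 4
Reactants: 5 2-methoxy-5-(triisopropylsilyloxy)-1,3-phenylene bis(2,2-dimethylpropanoate)
Product: 6 2-methoxy-5-(triisopropylsilyloxy)benzene-1,3-diol
Conditions: i-Bu2AlH, CH2Cl2, −78 to 0 °C; aq. KNaC4H4O6
Reagents that add atoms: none
Why: Reductive cleavage of the two aryl esters by hydride; an aryl TIPS ether is inert to i-Bu2AlH, so the symmetric diol is released without base or acid.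

Step 5
Reactants: 6 2-methoxy-5-(triisopropylsilyloxy)benzene-1,3-diol
Product: 7 4-iodo-2-methoxy-5-(triisopropylsilyloxy)benzene-1,3-diol
Conditions: NIS (1.0 equiv), CH2Cl2, −40 to 0 °C, dark
Reagents that add atoms: N-iodosuccinimide, SMILES O=C1CCC(=O)N1I
Why: Electrophilic aromatic iodination; C4 and C6 of 6 are equivalent, each ortho to one hydroxyl and para to the other, so one equivalent of reagent at low temperature should give a single mono-iodide with iodine between a hydroxyl and the silyloxy group.

Step 6
Reactants: 7 4-iodo-2-methoxy-5-(triisopropylsilyloxy)benzene-1,3-diol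
Product: 8 2-iodo-6-methoxy-3,5-bis(triisopropylsilyloxy)phenol
Conditions: TIPSCl (1.05 equiv), imidazole, CH2Cl2, 0 °C
Reagents that add atoms: chlorotriisopropylsilane, SMILES CC(C)[Si](Cl)(C(C)C)C(C)C
Why: Kinetic silylation; the hydroxyl at C1 of 7 has only the methoxy group as ortho neighbour, whereas the hydroxyl at C3 lies between methoxy and iodine and should react far more slowly with the bulky chlorosilane, so the hydroxyl ortho to iodine stays free.

Step 7
Reactants: 9 4-hydroxybenzaldehyde; 10 prenyl bromide (1-bromo-3-methylbut-2-ene)
Product: 11 4-(3-methylbut-2-enyloxy)benzaldehyde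
Conditions: K2CO3, acetone, reflux
Reagents that add atoms: prenyl bromide (10), SMILES CC(C)=CCBr
Why: Williamson ether synthesis by SN2 displacement at the primary allylic bromide; the aldehyde is untouched.

Step 8
Reactants: 11 4-(3-methylbut-2-enyloxy)benzaldehyde
Product: 12 1-ethynyl-4-(3-methylbut-2-enyloxy)benzene
Conditions: dimethyl (1-diazo-2-oxopropyl)phosphonate, K2CO3, MeOH, 0 °C to rt
Reagents that add atoms: dimethyl (1-diazo-2-oxopropyl)phosphonate, SMILES CC(=O)C(=[N+]=[N-])P(=O)(OC)OC (one carbon)
Why: Seyferth–Gilbert homologation in the Ohira–Bestmann form: methanolysis releases the diazomethylphosphonate anion, which adds to the aldehyde, loses phosphate and N2, and the alkylidene carbene rearranges by 1,2-hydride shift to the terminal alkyne; carbonate in methanol leaves the prenyl ether alone.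

Step 9
Reactants: 8 2-iodo-6-methoxy-3,5-bis(triisopropylsilyloxy)phenol; 12 1-ethynyl-4-(3-methylbut-2-enyloxy)benzene; 13 carbon monoxide
Product: 16 8-methoxy-2-[4-(3-methylbut-2-enyloxy)phenyl]-5,7-bis(triisopropylsilyloxy)-4H-chromen-4-one, via ynone 14 (not isolated), via enaminone 15 (not isolated)
Conditions: PdCl2(PPh3)2 (5 mol %), CO (10 bar), Et2NH, 90 °C, autoclave
Reagents that add atoms: carbon monoxide (13), SMILES [C-]#[O+]; diethylamine, SMILES CCNCC (held only in intermediate 15)
Why: This is a three-component carbonylative Sonogashira coupling with cyclisation in the same flask, the known route from 2-iodophenols and arylacetylenes to flavones. The divalent palladium precatalyst is reduced in situ to zerovalent palladium, which inserts into the C4a–I bond of 8; carbon monoxide 13 then migrates in to give an aroyl complex of divalent palladium, which takes up the acetylide formed from 12 and Et2NH and eliminates ynone 14 (C4a–C4 and C4–C3). Et2NH adds to the ynone in conjugate fashion to give enaminone 15, and the free phenol attacks the amine-bearing carbon and expels Et2NH (O1–C2), so ring C closes in an overall 6-endo-dig sense by addition–elimination. No stereocentre is formed. Carbonylative coupling must win over direct coupling, which would end in a 2-arylbenzofuran; CO pressure and the absence of copper secure this. Six-membered closure must win over 5-exo-dig closure to the aurone; the secondary amine secures this, because enaminone 15 can only be attacked at C2. Closure through O1 and not O5 is secured by the substrate, since the hydroxyl beside the methoxy group is the only free one ortho to the acyl group and O5 is held as its TIPS ether. The TIPS ethers and the trisubstituted allylic ether should tolerate Et2NH and carbonyl-ligated zerovalent palladium.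

Step 10
Reactants: 16 8-methoxy-2-[4-(3-methylbut-2-enyloxy)phenyl]-5,7-bis(triisopropylsilyloxy)-4H-chromen-4-one
Product: 19 3-hydroxy-8-methoxy-2-[4-(3-methylbut-2-enyloxy)phenyl]-5,7-bis(triisopropylsilyloxy)-4H-chromen-4-one, via 3-lithioflavone 17 (not isolated), via dimethyl 3-boronate 18 (not isolated)
Conditions: LiN(iPr)2, THF, −78 °C; B(OMe)3, −78 to 0 °C; AcOH, 30% aq. H2O2, 0 °C
Reagents that add atoms: hydrogen peroxide, SMILES OO (the 3-oxygen); trimethyl borate, SMILES COB(OC)OC (boron and methoxy groups of intermediate 18 only); lithium diisopropylamide, SMILES [Li]N(C(C)C)C(C)C (lithium of intermediate 17 only)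
Why: Deprotonation of the C3–H of a 2-arylchromone by a hindered lithium amide (known C3-lithiation of flavones), electrophilic borylation and oxidative 1,2-shift from boron to oxygen give the flavonol; the buffered peroxide acts at boron and should spare the prenyl alkene and the silyl ethers, which an epoxidation of C2=C3 would not.

Step 11
Reactants: 19 3-hydroxy-8-methoxy-2-[4-(3-methylbut-2-enyloxy)phenyl]-5,7-bis(triisopropylsilyloxy)-4H-chromen-4-one; 10 prenyl bromide
Product: 20 8-methoxy-3-(3-methylbut-2-enyloxy)-2-[4-(3-methylbut-2-enyloxy)phenyl]-5,7-bis(triisopropylsilyloxy)-4H-chromen-4-one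
Conditions: prenyl bromide, K2CO3, acetone, rt to 40 °C
Reagents that add atoms: prenyl bromide (10), SMILES CC(C)=CCBr
Why: Williamson etherification of the acidic enolic 3-hydroxyl, the only free hydroxyl in 19; anhydrous carbonate in acetone does not cleave aryl TIPS ethers.

Step 12
Reactants: 20 8-methoxy-3-(3-methylbut-2-enyloxy)-2-[4-(3-methylbut-2-enyloxy)phenyl]-5,7-bis(triisopropylsilyloxy)-4H-chromen-4-one
Product: 21 5,7-dihydroxy-8-methoxy-3-(3-methylbut-2-enyloxy)-2-[4-(3-methylbut-2-enyloxy)phenyl]-4H-chromen-4-one (5,7-dihydroxy-8-methoxy-3,4'-diprenyloxyflavone)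
Conditions: Bu4NF (2.2 equiv), AcOH, THF, 0 °C
Reagents that add atoms: none
Why: Fluoride-induced cleavage of both aryl silyl ethers, driven by Si–F bond formation; acetic acid buffers the phenoxides and the prenyl ethers are inert to fluoride.

## Compound list

1 | 2-methoxybenzene-1,3-diol (2-methoxyresorcinol) | COc1c(O)cccc1O | starting material
2 | 2-methoxy-1,3-phenylene bis(2,2-dimethylpropanoate) | COc1c(OC(=O)C(C)(C)C)cccc1OC(=O)C(C)(C)C | intermediate
3 | 2-methoxy-5-(4,4,5,5-tetramethyl-1,3,2-dioxaborolan-2-yl)-1,3-phenylene bis(2,2-dimethylpropanoate) | COc1c(OC(=O)C(C)(C)C)cc(B2OC(C)(C)C(C)(C)O2)cc1OC(=O)C(C)(C)C | intermediate (not isolated)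
4 | 5-hydroxy-2-methoxy-1,3-phenylene bis(2,2-dimethylpropanoate) | COc1c(OC(=O)C(C)(C)C)cc(O)cc1OC(=O)C(C)(C)C | intermediate
5 | 2-methoxy-5-(triisopropylsilyloxy)-1,3-phenylene bis(2,2-dimethylpropanoate) | COc1c(OC(=O)C(C)(C)C)cc(O[Si](C(C)C)(C(C)C)C(C)C)cc1OC(=O)C(C)(C)C | intermediate
6 | 2-methoxy-5-(triisopropylsilyloxy)benzene-1,3-diol | COc1c(O)cc(O[Si](C(C)C)(C(C)C)C(C)C)cc1O | intermediate
7 | 4-iodo-2-methoxy-5-(triisopropylsilyloxy)benzene-1,3-diol | COc1c(O)cc(O[Si](C(C)C)(C(C)C)C(C)C)c(I)c1O | intermediate
8 | 2-iodo-6-methoxy-3,5-bis(triisopropylsilyloxy)phenol | COc1c(O)c(I)c(O[Si](C(C)C)(C(C)C)C(C)C)cc1O[Si](C(C)C)(C(C)C)C(C)C | intermediate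
9 | 4-hydroxybenzaldehyde | O=Cc1ccc(O)cc1 | starting material
10 | prenyl bromide (1-bromo-3-methylbut-2-ene) | CC(C)=CCBr | starting material
11 | 4-(3-methylbut-2-enyloxy)benzaldehyde | O=Cc1ccc(OCC=C(C)C)cc1 | intermediate
12 | 1-ethynyl-4-(3-methylbut-2-enyloxy)benzene | C#Cc1ccc(OCC=C(C)C)cc1 | intermediate
13 | carbon monoxide | [C-]#[O+] | starting material
14 | 1-[2-hydroxy-3-methoxy-4,6-bis(triisopropylsilyloxy)phenyl]-3-[4-(3-methylbut-2-enyloxy)phenyl]prop-2-yn-1-one | O=C(C#Cc1ccc(OCC=C(C)C)cc1)c1c(O)c(OC)c(O[Si](C(C)C)(C(C)C)C(C)C)cc1O[Si](C(C)C)(C(C)C)C(C)C | intermediate (not isolated)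
15 | (E)-3-(diethylamino)-1-[2-hydroxy-3-methoxy-4,6-bis(triisopropylsilyloxy)phenyl]-3-[4-(3-methylbut-2-enyloxy)phenyl]prop-2-en-1-one (geometry as expected for a secondary-amine adduct; it does not affect the ring closure) | CCN(CC)/C(c1ccc(OCC=C(C)C)cc1)=C/C(=O)c1c(O)c(OC)c(O[Si](C(C)C)(C(C)C)C(C)C)cc1O[Si](C(C)C)(C(C)C)C(C)C | intermediate (not isolated)
16 | 8-methoxy-2-[4-(3-methylbut-2-enyloxy)phenyl]-5,7-bis(triisopropylsilyloxy)-4H-chromen-4-one | COc1c(O[Si](C(C)C)(C(C)C)C(C)C)cc(O[Si](C(C)C)(C(C)C)C(C)C)c2c(=O)cc(-c3ccc(OCC=C(C)C)cc3)oc12 | intermediate
17 | 3-lithio-8-methoxy-2-[4-(3-methylbut-2-enyloxy)phenyl]-5,7-bis(triisopropylsilyloxy)-4H-chromen-4-one | COc1c(O[Si](C(C)C)(C(C)C)C(C)C)cc(O[Si](C(C)C)(C(C)C)C(C)C)c2c(=O)c([Li])c(-c3ccc(OCC=C(C)C)cc3)oc12 | intermediate (not isolated)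
18 | dimethyl {8-methoxy-2-[4-(3-methylbut-2-enyloxy)phenyl]-4-oxo-5,7-bis(triisopropylsilyloxy)-4H-chromen-3-yl}boronate | COc1c(O[Si](C(C)C)(C(C)C)C(C)C)cc(O[Si](C(C)C)(C(C)C)C(C)C)c2c(=O)c(B(OC)OC)c(-c3ccc(OCC=C(C)C)cc3)oc12 | intermediate (not isolated)
19 | 3-hydroxy-8-methoxy-2-[4-(3-methylbut-2-enyloxy)phenyl]-5,7-bis(triisopropylsilyloxy)-4H-chromen-4-one | COc1c(O[Si](C(C)C)(C(C)C)C(C)C)cc(O[Si](C(C)C)(C(C)C)C(C)C)c2c(=O)c(O)c(-c3ccc(OCC=C(C)C)cc3)oc12 | intermediate
20 | 8-methoxy-3-(3-methylbut-2-enyloxy)-2-[4-(3-methylbut-2-enyloxy)phenyl]-5,7-bis(triisopropylsilyloxy)-4H-chromen-4-one | COc1c(O[Si](C(C)C)(C(C)C)C(C)C)cc(O[Si](C(C)C)(C(C)C)C(C)C)c2c(=O)c(OCC=C(C)C)c(-c3ccc(OCC=C(C)C)cc3)oc12 | intermediate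
21 | 5,7-dihydroxy-8-methoxy-3-(3-methylbut-2-enyloxy)-2-[4-(3-methylbut-2-enyloxy)phenyl]-4H-chromen-4-one | COc1c(O)cc(O)c2c(=O)c(OCC=C(C)C)c(-c3ccc(OCC=C(C)C)cc3)oc12 | target

## Step count and least certain steps

Total: 12 steps. Longest linear sequence: 10 steps (steps 1 to 6, then 9 to 12). The ring B alkyne is a two-step branch (steps 7 and 8).

**Step 9 (key step).** Oxidative addition at the electron-rich C–I bond with two ortho substituents may be slow. Three side paths could then overtake the three-component path: capture of the aroylpalladium by Et2NH to give an amide, direct alkynylation followed by benzofuran closure, and palladium-mediated loss of the 4'-prenyl group. The fallback takes the alkyne away from palladium and sets out from 8. Aminocarbonylation of 8 with N,O-dimethylhydroxylamine hydrochloride (Pd(OAc)2, Xantphos, CO 1 bar, Et3N, toluene, 80 °C) should give the Weinreb amide 2-hydroxy-N,3-dimethoxy-N-methyl-4,6-bis(triisopropylsilyloxy)benzamide F1. The lithium acetylide of 12 (n-BuLi, THF, −78 to 0 °C, 2.2 equivalents, one being spent on the phenol) then adds to F1 and gives ynone 14, which is isolated this time. Et2NH in ethanol at rt to 50 °C closes ring C through enaminone 15, and the route is rejoined at 16.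

**Step 6.** The two hydroxyls of 7 may not be discriminated cleanly, so that silylation occurs at the iodine-flanked oxygen or at both. The fallback leaves out the selective silylation and sets out from 7. Under the conditions of step 9, diol 7 reacts with 12 and 13; only the hydroxyl ortho to iodine can close the ring, giving 7-hydroxy-8-methoxy-2-[4-(3-methylbut-2-enyloxy)phenyl]-5-(triisopropylsilyloxy)-4H-chromen-4-one F2. Its single remaining hydroxyl is then silylated (TIPSCl, imidazole, DMF), and the route is rejoined at 16.

**Step 5.** The very electron-rich diol 6 may be iodinated twice or degraded oxidatively. The fallback moves the iodination to the less activated ester stage and sets out from 4. Ortho-iodination of 4 (NIS, TsOH cat., MeCN) gives 5-hydroxy-4-iodo-2-methoxy-1,3-phenylene bis(2,2-dimethylpropanoate) F3. Silylation (TIPSCl, imidazole, DMF) gives 4-iodo-2-methoxy-5-(triisopropylsilyloxy)-1,3-phenylene bis(2,2-dimethylpropanoate) F4. Reductive removal of the pivalates with i-Bu2AlH, which leaves the aryl iodide intact, rejoins the route at 7.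

**Step 10.** The 3-boronate may lose boron by protonation before oxygen is inserted. In the aqueous peroxide stage the 5-silyl ether may be lost, or a prenyl alkene may be epoxidised by peracid formed from AcOH and H2O2. The fallback replaces the boron relay by direct electrophilic oxygenation of the carbanion and sets out from 16. Lithiation as before gives 17, which is trapped with bis(trimethylsilyl) peroxide (THF, −78 °C to rt) to give 8-methoxy-2-[4-(3-methylbut-2-enyloxy)phenyl]-3-(trimethylsilyloxy)-5,7-bis(triisopropylsilyloxy)-4H-chromen-4-one F5. Its labile enol trimethylsilyl ether is hydrolysed on aqueous work-up with dilute citric acid, and the route is rejoined at 19.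

## Further compounds

F1 | step 9 | 2-hydroxy-N,3-dimethoxy-N-methyl-4,6-bis(triisopropylsilyloxy)benzamide | CON(C)C(=O)c1c(O)c(OC)c(O[Si](C(C)C)(C(C)C)C(C)C)cc1O[Si](C(C)C)(C(C)C)C(C)C
F2 | step 6 | 7-hydroxy-8-methoxy-2-[4-(3-methylbut-2-enyloxy)phenyl]-5-(triisopropylsilyloxy)-4H-chromen-4-one | COc1c(O)cc(O[Si](C(C)C)(C(C)C)C(C)C)c2c(=O)cc(-c3ccc(OCC=C(C)C)cc3)oc12
F3 | step 5 | 5-hydroxy-4-iodo-2-methoxy-1,3-phenylene bis(2,2-dimethylpropanoate) | COc1c(OC(=O)C(C)(C)C)cc(O)c(I)c1OC(=O)C(C)(C)C
F4 | step 5 | 4-iodo-2-methoxy-5-(triisopropylsilyloxy)-1,3-phenylene bis(2,2-dimethylpropanoate) | COc1c(OC(=O)C(C)(C)C)cc(O[Si](C(C)C)(C(C)C)C(C)C)c(I)c1OC(=O)C(C)(C)C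
F5 | step 10 | 8-methoxy-2-[4-(3-methylbut-2-enyloxy)phenyl]-3-(trimethylsilyloxy)-5,7-bis(triisopropylsilyloxy)-4H-chromen-4-one | COc1c(O[Si](C(C)C)(C(C)C)C(C)C)cc(O[Si](C(C)C)(C(C)C)C(C)C)c2c(=O)c(O[Si](C)(C)C)c(-c3ccc(OCC=C(C)C)cc3)oc12
A1 | alternative 1 | 1,4-dimethoxy-1,3-bis(trimethylsilyloxy)buta-1,3-diene (mixture of double-bond isomers) | COC=C(O[Si](C)(C)C)C=C(OC)O[Si](C)(C)C
A2 | alternative 1 | methyl 3-bromopropiolate | COC(=O)C#CBr
A3 | alternative 1 | methyl 2-bromo-4,6-dihydroxy-3-methoxybenzoate | COC(=O)c1c(O)cc(O)c(OC)c1Br
A4 | alternative 2 | (E)-2-benzyloxy-3-(4-benzyloxyphenyl)-3-[5-benzyloxy-2-methoxy-3-(pivaloyloxy)phenoxy]prop-2-enoic acid | OC(=O)/C(OCc1ccccc1)=C(\Oc1cc(OCc2ccccc2)cc(OC(=O)C(C)(C)C)c1OC)c1ccc(OCc2ccccc2)cc1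
A5 | alternative 2 | 3,5,4'-tris(benzyloxy)-8-methoxy-7-pivaloyloxyflavone | COc1c(OC(=O)C(C)(C)C)cc(OCc2ccccc2)c2c(=O)c(OCc3ccccc3)c(-c3ccc(OCc4ccccc4)cc3)oc12
A6 | alternative 3 | 3-allyloxy-4-methoxy-4-[4-oxo-5-(3-methylbut-2-enyloxy)-6-[4-(3-methylbut-2-enyloxy)phenyl]-4H-pyran-2-yl]cyclobut-2-en-1-one (racemic) | COC1(c2cc(=O)c(OCC=C(C)C)c(-c3ccc(OCC=C(C)C)cc3)o2)C(=O)C=C1OCC=C
A7 | alternative 3 | 7-allyloxy-5-hydroxy-8-methoxy-3,4'-diprenyloxyflavone | COc1c(OCC=C)cc(O)c2c(=O)c(OCC=C(C)C)c(-c3ccc(OCC=C(C)C)cc3)oc12
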